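**Retrosynthetic overview**
1. Target 16 ⇐ heptabenzyl precursor 15 by global hydrogenolysis.
2. 15 ⇐ hemiester 12 + (R)-alcohol 14: the ester C–O bond is made by Mitsunobu inversion, because the lactate carbon of the target is S whereas natural danshensu is R.
3. 12 ⇐ meso anhydride 11: a C–O bond is made by catalytic desymmetrising benzyl alcoholysis, which fixes the absolute sense of all four ring stereocentres.
4. 11 ⇐ meso all-trans diacid 10 ⇐ all-cis diaryl cyclobutane 8 ⇐ two amide-directed C–H arylations of purchased cyclobutane 1 (aryl groups land cis to each other; the carboxyl carbons are then equilibrated trans).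
5. Rings: the cyclobutane is bought; the only ring formed is the anhydride bridge (step 6), which is opened again in step 7.

Assumption: the sense of induction in step 7 cannot be predicted, so the route is written for (DHQD)2AQN and the pseudo-enantiomeric (DHQ)2AQN is substituted if the first run gives the mirror-image hemiester.

**Step 1**
Reactants: 1 cis-3-(methoxycarbonyl)cyclobutane-1-carboxylic acid; 2 2-(methylsulfanyl)aniline
Product: 3 methyl cis-3-{[2-(methylsulfanyl)phenyl]carbamoyl}cyclobutane-1-carboxylate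
Conditions: DIC (1.2 equiv), DMAP (0.1 equiv), CH2Cl2, 0 °C to rt
Reagents that add atoms: none
Why: Carbodiimide (Steglich-type) amide coupling installs the N,S-bidentate directing group; no stereocentre is touched and the cis 1,3-relationship is carried over.

**Step 2**
Reactants: 4 1,2-bis(benzyloxy)benzene
Product: 5 1,2-bis(benzyloxy)-4-iodobenzene
Conditions: NIS (1.05 equiv), TFA (0.1 equiv), MeCN, rt
Reagents that add atoms: N-iodosuccinimide, O=C1CCC(=O)N1I
Why: Electrophilic aromatic iodination para to an alkoxy group, as for veratrole; no stereocentre is involved.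

**Step 3**
Reactants: 3 methyl cis-3-{[2-(methylsulfanyl)phenyl]carbamoyl}cyclobutane-1-carboxylate; 5 1,2-bis(benzyloxy)-4-iodobenzene
Product: 6 methyl 2-[3,4-bis(benzyloxy)phenyl]-3-{[2-(methylsulfanyl)phenyl]carbamoyl}cyclobutane-1-carboxylate (all-cis; racemic)
Conditions: 5 (2 equiv), Pd(OAc)2 (15 mol %), Ag2CO3 (1.5 equiv), PivOH (1 equiv), HFIP, 90 °C
Reagents that add atoms: none
Why: Daugulis-type amide-directed β-C(sp3)–H arylation through a divalent/tetravalent palladium cycle; the five-membered palladacycle can form only at a methylene C–H on the amide face, so the aryl group is delivered cis to the amide and to the cis ester, and HFIP/PivOH holds the reaction at mono-arylation as known for this auxiliary on cyclobutanes.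

**Step 4**
Reactants: 6 all-cis mono-aryl amide ester; 7 1-(benzyloxy)-4-iodobenzene
Product: 8 methyl 2-[3,4-bis(benzyloxy)phenyl]-4-[4-(benzyloxy)phenyl]-3-{[2-(methylsulfanyl)phenyl]carbamoyl}cyclobutane-1-carboxylate (all-cis; racemic)
Conditions: 7 (3 equiv), Pd(OAc)2 (20 mol %), Ag2CO3 (1.5 equiv), PivOH (1 equiv), t-BuOH, 100 °C
Reagents that add atoms: none
Why: A second directed C–H arylation of the same type at the remaining methylene, again on the amide face, so the two aryl groups are cis to each other, which is the 2,4-relationship kept in the target.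

**Step 5**
Reactants: 8 all-cis diaryl amide ester
Product: 10 2-[3,4-bis(benzyloxy)phenyl]-4-[4-(benzyloxy)phenyl]cyclobutane-1,3-dicarboxylic acid (all-trans; meso), via all-trans amide ester 9 (not isolated)
Conditions: KOtBu (3 equiv), THF, 50 °C; then KOH (20 equiv), EtOH/H2O, 130 °C (sealed tube); then aq HCl
Reagents that add atoms: potassium hydroxide, [K+].[OH-]
Why: Enolate epimerisation moves both carbonyl-bearing carbons to the all-trans (all-pseudoequatorial) thermodynamic isomer, then amide and ester are hydrolysed; the aryl-bearing carbons cannot epimerise, so the cis-diaryl relation stays and the diacid is meso.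

**Step 6**
Reactants: 10 meso all-trans diacid
Product: 11 6-[3,4-bis(benzyloxy)phenyl]-7-[4-(benzyloxy)phenyl]-3-oxabicyclo[3.1.1]heptane-2,4-dione (meso; both aryl groups anti to the anhydride bridge)
Conditions: DCC (1.05 equiv), CH2Cl2, 0 °C to rt; filter; recrystallise
Reagents that add atoms: none
Why: Carbodiimide dehydration of a cis-1,3-diacid to the bridged cyclic anhydride; conditions are neutral and cold so nothing epimerises, and only the cis-diacid can bridge.

**Step 7**
Reactants: 11 meso anhydride
Product: 12 1-benzyl hydrogen 2-[4-(benzyloxy)phenyl]-4-[3,4-bis(benzyloxy)phenyl]cyclobutane-1,3-dicarboxylate (all-trans; seen from the aryl face the order CO2Bn, 4-(benzyloxy)phenyl, CO2H, 3,4-bis(benzyloxy)phenyl runs clockwise)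
Conditions: (DHQD)2AQN (30 mol %), BnOH (3 equiv), MTBE, −30 °C; aq HCl wash
Reagents that add atoms: benzyl alcohol, OCc1ccccc1
Why: Proposed new method: enantiotopic-carbonyl-selective benzyl alcoholysis of a bridged cyclobutane-1,3-dicarboxylic anhydride whose two C=O groups differ only through the distal aryl pair; the quinuclidine nitrogen activates BnOH as a general base as in the known alkaloid-catalysed opening of meso succinic and 3-substituted glutaric anhydrides, while the electron-poor anthraquinone wall is expected to stack on the more electron-rich 3,4-bis(benzyloxy)phenyl ring, so the catalyst docks from the side of that ring and its handedness then picks one carbonyl, which sets the absolute configuration of all four ring carbons in the C–O bond-forming event; closest known reaction type: cinchona-alkaloid-catalysed desymmetrising alcoholysis of meso cyclic anhydrides (with peptide-catalysed remote desymmetrisation as the model for distal recognition).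

**Step 8**
Reactants: 13 sodium (R)-3-(3,4-dihydroxyphenyl)-2-hydroxypropanoate (sodium danshensu)
Product: 14 benzyl (R)-3-[3,4-bis(benzyloxy)phenyl]-2-hydroxypropanoate
Conditions: BnBr (3.2 equiv), K2CO3 (2.5 equiv), DMF, rt, N2
Reagents that add atoms: benzyl bromide, BrCc1ccccc1
Why: Williamson-type O-benzylation of the carboxylate and both phenoxides; the secondary alcohol is not ionised by K2CO3 and the stereocentre is untouched.

**Step 9**
Reactants: 12 hemiester; 14 benzyl (R)-3-[3,4-bis(benzyloxy)phenyl]-2-hydroxypropanoate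
Product: 15 1-benzyl 3-{(S)-1-(benzyloxy)-3-[3,4-bis(benzyloxy)phenyl]-1-oxopropan-2-yl} 2-[4-(benzyloxy)phenyl]-4-[3,4-bis(benzyloxy)phenyl]cyclobutane-1,3-dicarboxylate (ring configuration as in 16)
Conditions: 14 (1.2 equiv), PPh3 (1.5 equiv), DIAD (1.5 equiv), THF, 0 °C to rt
Reagents that add atoms: none
Why: Mitsunobu esterification; the carboxylate of 12 displaces the oxyphosphonium-activated carbinol of 14 by SN2 with inversion, converting the R alcohol into the S ester carbon of the target, and the ring stereocentres are not touched.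

**Step 10**
Reactants: 15 heptabenzyl precursor
Product: 16 (1R,2R,3S,4S)-3-{[(S)-1-carboxy-2-(3,4-dihydroxyphenyl)ethoxy]carbonyl}-4-(3,4-dihydroxyphenyl)-2-(4-hydroxyphenyl)cyclobutane-1-carboxylic acid (CNP0270917.2)
Conditions: H2 (1 atm), 10 % Pd/C, THF/MeOH, rt
Reagents that add atoms: none
Why: Catalytic hydrogenolysis removes the five benzyl ethers and two benzyl esters; there is no alkene and no benzylic C–O stereocentre, so no stereocentre is scrambled.

**Compound list**
1 | cis-3-(methoxycarbonyl)cyclobutane-1-carboxylic acid | COC(=O)[C@H]1C[C@@H](C(=O)O)C1 | starting material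
2 | 2-(methylsulfanyl)aniline | CSc1ccccc1N | starting material
3 | methyl cis-3-{[2-(methylsulfanyl)phenyl]carbamoyl}cyclobutane-1-carboxylate | COC(=O)[C@H]1C[C@@H](C(=O)Nc2ccccc2SC)C1 | intermediate
4 | 1,2-bis(benzyloxy)benzene | c1ccc(COc2ccccc2OCc2ccccc2)cc1 | starting material
5 | 1,2-bis(benzyloxy)-4-iodobenzene | Ic1ccc(OCc2ccccc2)c(OCc2ccccc2)c1 | intermediate
6 | methyl 2-[3,4-bis(benzyloxy)phenyl]-3-{[2-(methylsulfanyl)phenyl]carbamoyl}cyclobutane-1-carboxylate, all-cis (racemic, one enantiomer drawn) | O=C(Nc1ccccc1SC)[C@H]1[C@@H](c2ccc(OCc3ccccc3)c(OCc3ccccc3)c2)[C@@H](C(=O)OC)C1 | intermediate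
7 | 1-(benzyloxy)-4-iodobenzene | Ic1ccc(OCc2ccccc2)cc1 | starting material
8 | methyl 2-[3,4-bis(benzyloxy)phenyl]-4-[4-(benzyloxy)phenyl]-3-{[2-(methylsulfanyl)phenyl]carbamoyl}cyclobutane-1-carboxylate, all-cis (racemic, one enantiomer drawn) | O=C(Nc1ccccc1SC)[C@H]1[C@@H](c2ccc(OCc3ccccc3)c(OCc3ccccc3)c2)[C@@H](C(=O)OC)[C@H]1c1ccc(OCc2ccccc2)cc1 | intermediate
9 | same constitution as 8, all-trans: amide and ester on one face, both aryl groups on the other (racemic, one enantiomer drawn; not isolated) | O=C(Nc1ccccc1SC)[C@@H]1[C@@H](c2ccc(OCc3ccccc3)c(OCc3ccccc3)c2)[C@H](C(=O)OC)[C@H]1c1ccc(OCc2ccccc2)cc1 | intermediate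
10 | 2-[3,4-bis(benzyloxy)phenyl]-4-[4-(benzyloxy)phenyl]cyclobutane-1,3-dicarboxylic acid, all-trans, meso | O=C(O)[C@@H]1[C@@H](c2ccc(OCc3ccccc3)cc2)[C@H](C(=O)O)[C@H]1c1ccc(OCc2ccccc2)c(OCc2ccccc2)c1 | intermediate
11 | 6-[3,4-bis(benzyloxy)phenyl]-7-[4-(benzyloxy)phenyl]-3-oxabicyclo[3.1.1]heptane-2,4-dione, meso, aryl groups anti to the anhydride bridge | O=C3[C@@H]1[C@@H](c2ccc(OCc4ccccc4)cc2)[C@H](C(=O)O3)[C@H]1c1ccc(OCc2ccccc2)c(OCc2ccccc2)c1 | intermediate
12 | 1-benzyl hydrogen 2-[4-(benzyloxy)phenyl]-4-[3,4-bis(benzyloxy)phenyl]cyclobutane-1,3-dicarboxylate, all-trans, single enantiomer | O=C(OCc1ccccc1)[C@@H]1[C@@H](c2ccc(OCc3ccccc3)cc2)[C@H](C(=O)O)[C@H]1c1ccc(OCc2ccccc2)c(OCc2ccccc2)c1 | intermediate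
13 | sodium (R)-3-(3,4-dihydroxyphenyl)-2-hydroxypropanoate (sodium danshensu) | [Na+].[O-]C(=O)[C@H](O)Cc1ccc(O)c(O)c1 | starting material
14 | benzyl (R)-3-[3,4-bis(benzyloxy)phenyl]-2-hydroxypropanoate | O=C(OCc1ccccc1)[C@H](O)Cc1ccc(OCc2ccccc2)c(OCc2ccccc2)c1 | intermediate
15 | 1-benzyl 3-{(S)-1-(benzyloxy)-3-[3,4-bis(benzyloxy)phenyl]-1-oxopropan-2-yl} 2-[4-(benzyloxy)phenyl]-4-[3,4-bis(benzyloxy)phenyl]cyclobutane-1,3-dicarboxylate | O=C(OCc1ccccc1)[C@@H]1[C@@H](c2ccc(OCc3ccccc3)cc2)[C@H](C(=O)O[C@@H](Cc2ccc(OCc3ccccc3)c(OCc3ccccc3)c2)C(=O)OCc2ccccc2)[C@H]1c1ccc(OCc2ccccc2)c(OCc2ccccc2)c1 | intermediate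
16 | (1R,2R,3S,4S)-3-{[(S)-1-carboxy-2-(3,4-dihydroxyphenyl)ethoxy]carbonyl}-4-(3,4-dihydroxyphenyl)-2-(4-hydroxyphenyl)cyclobutane-1-carboxylic acid | O=C(O)[C@@H]1[C@@H](c2ccc(O)cc2)[C@H](C(=O)O[C@@H](Cc2ccc(O)c(O)c2)C(=O)O)[C@H]1c1ccc(O)c(O)c1 | target

**Totals and risks**
Total step count: 10. Longest linear sequence: 8 (steps 1, 3, 4, 5, 6, 7, 9, 10).

Most likely to fail, first: step 7 (the proposed new step). The two carbonyls of 11 differ only through the distal aryl pair, so the enantiomer ratio may be modest. Any shortfall is removed after step 9, because the minor hemiester then gives a diastereomer of 15. The fallback uses known chemistry and replaces catalysis by resolution: setting out from 11, BnOH with DMAP/Et3N gives the racemic hemiester, that is 12 together with the enantiomeric hemiester F1. Mitsunobu coupling of this mixture with 14 under the step 9 conditions gives 15 and the core-mirrored diastereomeric ester F2. These are separated by preparative HPLC or crystallisation, and the route is rejoined at 15.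

Second: step 4. The second arylation must build an all-cis tetrasubstituted cyclobutane and may stall for steric reasons. The fallback changes the order of events: setting out from 6, KHMDS in THF at −78 °C inverts the ester carbon to give the C3-epimeric mono-aryl amide ester F3, whose remaining methylene is far less congested. Arylation of F3 with 7 under the step 4 conditions gives the diaryl amide ester F4 (amide cis to both aryl groups, ester trans). The step 5 conditions then only have to invert the amide carbon, and the route is rejoined at 10.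

Third: step 5. Direct hydrolysis of the hindered anilide needs 130 °C and may be incomplete or degrade the material. The fallback activates the amide instead: setting out from 8, KOtBu in THF gives 9, which is now isolated. Boc2O with DMAP in MeCN converts 9 into the N-Boc amide F5. LiOH/H2O2 in THF/H2O at 0 °C to rt then cleaves the activated amide and saponifies the methyl ester, and the route is rejoined at 10.

**Further compounds**
F1 | step 7 | 1-benzyl hydrogen 2-[4-(benzyloxy)phenyl]-4-[3,4-bis(benzyloxy)phenyl]cyclobutane-1,3-dicarboxylate, enantiomer of 12 | O=C(OCc1ccccc1)[C@H]1[C@H](c2ccc(OCc3ccccc3)cc2)[C@@H](C(=O)O)[C@@H]1c1ccc(OCc2ccccc2)c(OCc2ccccc2)c1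
F2 | step 7 | diastereomer of 15 with mirror-image cyclobutane core and (S)-lactate ester | O=C(OCc1ccccc1)[C@H]1[C@H](c2ccc(OCc3ccccc3)cc2)[C@@H](C(=O)O[C@@H](Cc2ccc(OCc3ccccc3)c(OCc3ccccc3)c2)C(=O)OCc2ccccc2)[C@@H]1c1ccc(OCc2ccccc2)c(OCc2ccccc2)c1
F3 | step 4 | methyl 2-[3,4-bis(benzyloxy)phenyl]-3-{[2-(methylsulfanyl)phenyl]carbamoyl}cyclobutane-1-carboxylate, ester trans to amide and aryl (racemic, one enantiomer drawn) | O=C(Nc1ccccc1SC)[C@H]1[C@@H](c2ccc(OCc3ccccc3)c(OCc3ccccc3)c2)[C@H](C(=O)OC)C1
F4 | step 4 | methyl 2-[3,4-bis(benzyloxy)phenyl]-4-[4-(benzyloxy)phenyl]-3-{[2-(methylsulfanyl)phenyl]carbamoyl}cyclobutane-1-carboxylate, amide cis to both aryl groups, ester trans (racemic, one enantiomer drawn) | O=C(Nc1ccccc1SC)[C@H]1[C@@H](c2ccc(OCc3ccccc3)c(OCc3ccccc3)c2)[C@H](C(=O)OC)[C@H]1c1ccc(OCc2ccccc2)cc1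
F5 | step 5 | N-Boc derivative of 9: methyl all-trans 2-[3,4-bis(benzyloxy)phenyl]-4-[4-(benzyloxy)phenyl]-3-{(tert-butoxycarbonyl)[2-(methylsulfanyl)phenyl]carbamoyl}cyclobutane-1-carboxylate (racemic, one enantiomer drawn) | O=C(N(C(=O)OC(C)(C)C)c1ccccc1SC)[C@@H]1[C@@H](c2ccc(OCc3ccccc3)c(OCc3ccccc3)c2)[C@H](C(=O)OC)[C@H]1c1ccc(OCc2ccccc2)cc1
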